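Retrosynthesis: the four resorcinol O-benzyl groups and the chain C=C are put back, the furan is returned to its 2,3-dihydro level, and then C3–C3a and O1–C2 are cut together.
This double cut is possible because furan C2 (with its 4-hydroxyphenyl) and C3 (with its aroyl group) are C-beta and C-alpha of one 4-hydroxychalcone, while O1, C7a, C3a and the benzo ring with its C5 three-carbon aryl ketone chain are the phenol ring and enone of a second one: the target is a dehydro-dimer of a single chalcone.
The monomer is cut at its enone C=C into 2,4-bis(benzyloxy)acetophenone and MOM-protected 4-hydroxybenzaldehyde.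
Forward: aldol condensation gives the chalcone; anodic coupling closes the dihydrofuran (the only ring made); dehydrogenation gives the benzofuran; one hydrogenation saturates the chain and frees the four resorcinol hydroxyls.
Stereochemistry: the target is achiral; the coupling gives the racemic trans-2,3 dimer under substrate control and both centres vanish on aromatisation; the E enone geometry comes from the condensation and is removed at the end.

Key step: step 5

Remark: because the target has no stereocentre, the dimer is made and used as the racemate; benzyl ethers replace methyl ethers on the resorcinol rings so that the last hydrogenation also deprotects.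

Step 1
Reactants: 1 2,4-dihydroxyacetophenone
Product: 2 1-[2,4-bis(benzyloxy)phenyl]ethan-1-one
Conditions: BnBr (2.5 equiv), K2CO3 (3 equiv), DMF, 80 °C
Reagents that add atoms: benzyl bromide, BrCc1ccccc1
Why: Williamson ether synthesis, in which carbonate deprotonates both phenols and the phenoxides displace bromide, the hydrogen-bonded 2-OH needing the excess reagent and warm DMF; no stereocentre is formed.

Step 2
Reactants: 3 4-hydroxybenzaldehyde
Product: 4 4-(methoxymethoxy)benzaldehyde
Conditions: MOMCl (1.3 equiv), K2CO3, acetone, 0 °C to rt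
Reagents that add atoms: chloromethyl methyl ether, COCCl
Why: Williamson-type O-alkylation of the acidic para-formyl phenoxide with the reactive alpha-chloro ether gives the MOM acetal, which keeps an unreactive phenolate-aldehyde from forming in the basic condensation of step 3.

Step 3
Reactants: 2 1-[2,4-bis(benzyloxy)phenyl]ethan-1-one; 4 4-(methoxymethoxy)benzaldehyde
Product: 6 (E)-1-[2,4-bis(benzyloxy)phenyl]-3-[4-(methoxymethoxy)phenyl]prop-2-en-1-one, via aldol adduct 5 (not isolated)
Conditions: KOH (50% aq), EtOH–THF, rt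
Reagents that add atoms: none
Why: Claisen–Schmidt (crossed aldol) condensation, in which the methyl ketone enolate of 2 adds to the non-enolisable aldehyde 4 and aldol 5 loses water by E1cB to give the E-enone under equilibrating conditions, benzyl and MOM ethers being inert to hydroxide.

Step 4
Reactants: 6 (E)-1-[2,4-bis(benzyloxy)phenyl]-3-[4-(methoxymethoxy)phenyl]prop-2-en-1-one
Product: 7 (E)-1-[2,4-bis(benzyloxy)phenyl]-3-(4-hydroxyphenyl)prop-2-en-1-one
Conditions: conc. HCl (cat.), MeOH–THF, 50 °C
Reagents that add atoms: none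
Why: Acid-catalysed cleavage of the MOM acetal (transacetalisation to methanol) frees the one phenol that is to be oxidised, while the aryl benzyl ethers and the enone, which has no 2'-hydroxyl that could close a flavanone, are untouched.

Step 5
Reactants: 7 (E)-1-[2,4-bis(benzyloxy)phenyl]-3-(4-hydroxyphenyl)prop-2-en-1-one (two molecules)
Product: 10 (2R*,3R*)-3-[2,4-bis(benzyloxy)benzoyl]-5-{(E)-3-[2,4-bis(benzyloxy)phenyl]-3-oxoprop-1-en-1-yl}-2-(4-hydroxyphenyl)-2,3-dihydro-1-benzofuran (racemic trans dimer), via coupled dienone 8 (not isolated), via quinone methide phenol 9 (not isolated)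
Conditions: graphite anode, Pt cathode, divided cell, controlled potential at the first anodic wave of 7, about 0.8–1.0 F per mol, 2,6-lutidine (2 equiv), nBu4NBF4 (0.1 M), MeCN–CH2Cl2, 0 °C; catholyte AcOH, nBu4NBF4, MeCN
Reagents that add atoms: none
Why: Proton-coupled one-electron oxidation of the phenol gives a phenoxyl radical whose spin sits on oxygen, the two ortho carbons and, through the styryl double bond, C-alpha of the enone; C-alpha of one radical bonds to an ortho carbon of another (C3–C3a) to give 8, which tautomerises to phenol 9, and the phenol oxygen then adds to the quinone methide carbon (O1–C2). The closest known reaction is the oxidative 8–5' dehydrodimerisation of 4-hydroxycinnamate esters, amides and propenylphenols to trans-2-aryl-2,3-dihydrobenzofurans with Ag2O, peroxidase or a carbon anode, and 7 is the aryl ketone member of the same 4-hydroxycinnamoyl class. The dihydrofuran closes by 5-exo-trig oxa-Michael addition of the phenol oxygen to the exocyclic quinone methide carbon, which restores both aromatic rings. No chiral element is present, so the product is racemic; the trans relation of C2 and C3 is set in the ring closure, where the 4-hydroxyphenyl and aroyl groups take opposite faces, and is backed thermodynamically because C3 is alpha to a ketone. The step needs C-alpha-to-ortho pairing over C-alpha-to-C-alpha, C-alpha-to-oxygen and ortho-to-ortho pairing; spin density at C-alpha, the two free ortho positions and the para position blocked by the side chain favour it, and only the C–C coupled intermediate carries an internal phenol that traps its quinone methide irreversibly. The benzylated resorcinol rings are not oxidised at the potential of the phenol wave, the charge is limited so that the less easily oxidised alkylphenol of the dimer is spared, and the divided cell keeps the enones away from the cathode.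

Step 6
Reactants: 10 racemic trans dimer
Product: 11 (E)-1-[2,4-bis(benzyloxy)phenyl]-3-{3-[2,4-bis(benzyloxy)benzoyl]-2-(4-hydroxyphenyl)-1-benzofuran-5-yl}prop-2-en-1-one
Conditions: DDQ (1.3 equiv), 1,4-dioxane, 90 °C
Reagents that add atoms: none
Why: Quinone dehydrogenation, in which DDQ takes hydride from C2 (benzylic, oxygen-bearing and stabilised by the para-hydroxyphenyl group) and loss of the acidic C3 proton aromatises the furan, as known for 8–5' dihydrobenzofuran neolignans; both stereocentres are removed and the enone and the unactivated benzyl ethers are not oxidised.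

Step 7
Reactants: 11 (E)-1-[2,4-bis(benzyloxy)phenyl]-3-{3-[2,4-bis(benzyloxy)benzoyl]-2-(4-hydroxyphenyl)-1-benzofuran-5-yl}prop-2-en-1-one
Product: 13 isolophirone C, via saturated tetrabenzyl ether 12 (not isolated)
Conditions: H2 (1 atm), Pd/C (10% palladium on carbon), THF–MeOH, rt
Reagents that add atoms: none
Why: Heterogeneous catalytic hydrogenation followed by hydrogenolysis, in which the disubstituted enone C=C is saturated first to give 12 and the four aryl benzyl ethers are then cleaved to toluene, while the fully substituted furan double bond (part of the aromatic benzofuran and of a vinylogous ester) and the two oxygen-rich aryl ketones should resist reduction at 1 atm; no stereocentre remains.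

Compound list
1 | 2,4-dihydroxyacetophenone | CC(=O)c1ccc(O)cc1O | starting material
2 | 1-[2,4-bis(benzyloxy)phenyl]ethan-1-one | CC(=O)c1ccc(OCc2ccccc2)cc1OCc1ccccc1 | intermediate
3 | 4-hydroxybenzaldehyde | O=Cc1ccc(O)cc1 | starting material
4 | 4-(methoxymethoxy)benzaldehyde | COCOc1ccc(C=O)cc1 | intermediate
5 | (3RS)-1-[2,4-bis(benzyloxy)phenyl]-3-hydroxy-3-[4-(methoxymethoxy)phenyl]propan-1-one (aldol adduct, racemic, one enantiomer drawn, not isolated) | COCOc1ccc([C@H](O)CC(=O)c2ccc(OCc3ccccc3)cc2OCc2ccccc2)cc1 | intermediate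
6 | (E)-1-[2,4-bis(benzyloxy)phenyl]-3-[4-(methoxymethoxy)phenyl]prop-2-en-1-one | COCOc1ccc(/C=C/C(=O)c2ccc(OCc3ccccc3)cc2OCc2ccccc2)cc1 | intermediate
7 | (E)-1-[2,4-bis(benzyloxy)phenyl]-3-(4-hydroxyphenyl)prop-2-en-1-one | O=C(/C=C/c1ccc(O)cc1)c1ccc(OCc2ccccc2)cc1OCc1ccccc1 | intermediate
8 | 6-{1-[2,4-bis(benzyloxy)benzoyl]-2-(4-oxocyclohexa-2,5-dien-1-ylidene)ethyl}-4-{(E)-3-[2,4-bis(benzyloxy)phenyl]-3-oxoprop-1-en-1-yl}cyclohexa-2,4-dien-1-one (coupled dienone, mixture of diastereomers, not isolated) | O=C1C=CC(/C=C/C(=O)c2ccc(OCc3ccccc3)cc2OCc2ccccc2)=CC1C(C(=O)c1ccc(OCc2ccccc2)cc1OCc1ccccc1)C=C1C=CC(=O)C=C1 | intermediate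
9 | (2RS)-1-[2,4-bis(benzyloxy)phenyl]-2-(5-{(E)-3-[2,4-bis(benzyloxy)phenyl]-3-oxoprop-1-en-1-yl}-2-hydroxyphenyl)-3-(4-oxocyclohexa-2,5-dien-1-ylidene)propan-1-one (quinone methide phenol, racemic, one enantiomer drawn, not isolated) | Oc1ccc(/C=C/C(=O)c2ccc(OCc3ccccc3)cc2OCc2ccccc2)cc1[C@@H](C(=O)c1ccc(OCc2ccccc2)cc1OCc1ccccc1)C=C1C=CC(=O)C=C1 | intermediate
10 | (2R*,3R*)-3-[2,4-bis(benzyloxy)benzoyl]-5-{(E)-3-[2,4-bis(benzyloxy)phenyl]-3-oxoprop-1-en-1-yl}-2-(4-hydroxyphenyl)-2,3-dihydro-1-benzofuran (racemic, 2-aryl and 3-aroyl trans, the 2R,3R enantiomer drawn) | O1[C@@H](c2ccc(O)cc2)[C@H](C(=O)c2ccc(OCc3ccccc3)cc2OCc2ccccc2)c2cc(/C=C/C(=O)c3ccc(OCc4ccccc4)cc3OCc3ccccc3)ccc12 | intermediate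
11 | (E)-1-[2,4-bis(benzyloxy)phenyl]-3-{3-[2,4-bis(benzyloxy)benzoyl]-2-(4-hydroxyphenyl)-1-benzofuran-5-yl}prop-2-en-1-one | O=C(/C=C/c1ccc2oc(-c3ccc(O)cc3)c(C(=O)c3ccc(OCc4ccccc4)cc3OCc3ccccc3)c2c1)c1ccc(OCc2ccccc2)cc1OCc1ccccc1 | intermediate
12 | 1-[2,4-bis(benzyloxy)phenyl]-3-{3-[2,4-bis(benzyloxy)benzoyl]-2-(4-hydroxyphenyl)-1-benzofuran-5-yl}propan-1-one (saturated tetrabenzyl ether, not isolated) | O=C(CCc1ccc2oc(-c3ccc(O)cc3)c(C(=O)c3ccc(OCc4ccccc4)cc3OCc3ccccc3)c2c1)c1ccc(OCc2ccccc2)cc1OCc1ccccc1 | intermediate
13 | isolophirone C, 1-(2,4-dihydroxyphenyl)-3-[3-(2,4-dihydroxybenzoyl)-2-(4-hydroxyphenyl)-1-benzofuran-5-yl]propan-1-one (achiral) | O=C(CCc1ccc2oc(-c3ccc(O)cc3)c(C(=O)c3ccc(O)cc3O)c2c1)c1ccc(O)cc1O | target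

Total step count: 7
Longest linear sequence: 6 steps (steps 1, 3, 4, 5, 6, 7 from 1, or steps 2 to 7 from 3)

Steps most likely to fail

Step 5. What may go wrong: the phenoxyl radicals may pair through other positions (C-alpha to C-alpha, C-alpha to oxygen, ortho to ortho), and the dimer phenol may be oxidised further to oligomers that coat the anode. Fallback: the same two ring bonds are made one after the other with palladium instead of by radical pairing. It sets out from 7 and 4 and comes back at 11, so step 6 is bypassed as well.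
- Phenoxide-selective mono-iodination of 7 (I2, morpholine, CH2Cl2, 0 °C) should give (E)-1-[2,4-bis(benzyloxy)phenyl]-3-(4-hydroxy-3-iodophenyl)prop-2-en-1-one F1.
- Seyferth–Gilbert homologation of 4 with dimethyl (1-diazo-2-oxopropyl)phosphonate (K2CO3, MeOH, rt) should give 1-ethynyl-4-(methoxymethoxy)benzene F2.
- Sonogashira coupling of F1 with F2 (PdCl2(PPh3)2, CuI, Et3N, THF, rt) makes the C3a–C3 bond and should give (E)-1-[2,4-bis(benzyloxy)phenyl]-3-(4-hydroxy-3-{[4-(methoxymethoxy)phenyl]ethynyl}phenyl)prop-2-en-1-one F3; it is kept at room temperature so that it does not cyclise before the carbonyl is in place.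
- Benzylation of commercial 4-iodoresorcinol (BnBr, K2CO3, DMF) should give 2,4-bis(benzyloxy)-1-iodobenzene F4.
- Carbonylative annulation of F3 with F4 (Pd(PPh3)4, K2CO3, CO 1 atm, MeCN, 50 °C) follows: the aroylpalladium iodide formed from F4 and CO activates the alkyne, the phenoxide closes O1–C2, and reductive elimination joins C3 to the aroyl carbon. This should give (E)-1-[2,4-bis(benzyloxy)phenyl]-3-{3-[2,4-bis(benzyloxy)benzoyl]-2-[4-(methoxymethoxy)phenyl]-1-benzofuran-5-yl}prop-2-en-1-one F5.
- Acid cleavage of the MOM group under the conditions of step 4 returns 11.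

Step 6. What may go wrong: the quinone may oxidise the free 4-hydroxyphenyl ring (quinone methide formation with opening of the dihydrofuran, or phenol–quinone adducts) faster than it takes hydride from C2. Fallback: dehydrogenation through the enol of the C3 ketone (Saegusa–Ito oxidation) instead of hydride abstraction. It sets out from 10 and comes back at 11.
- TMSOTf and Et3N (CH2Cl2, 0 °C) silylate the phenol and turn the C3 aroyl group into its silyl enol ether without a free enolate, so the ring oxygen is not eliminated. This should give (2RS)-3-{[2,4-bis(benzyloxy)phenyl][(trimethylsilyl)oxy]methylidene}-5-{(E)-3-[2,4-bis(benzyloxy)phenyl]-3-oxoprop-1-en-1-yl}-2-{4-[(trimethylsilyl)oxy]phenyl}-2,3-dihydro-1-benzofuran F6 (enol ether geometry not controlled).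
- Pd(OAc)2 in MeCN forms the C3 palladium enolate, and beta-hydride elimination of the C2 hydrogen gives the aromatic furan as (E)-1-[2,4-bis(benzyloxy)phenyl]-3-(3-[2,4-bis(benzyloxy)benzoyl]-2-{4-[(trimethylsilyl)oxy]phenyl}-1-benzofuran-5-yl)prop-2-en-1-one F7.
- K2CO3 in MeOH removes the aryl silyl ether and gives 11.

Step 7. What may go wrong: reduction may run past the target (an aryl ketone reduced to the alcohol or methylene, or the furan saturated) before the last benzyl ether is gone, or the reaction may stall at partly benzylated material. Fallback: the two events are separated and hydrogenolysis is dropped. It sets out from 11 and comes back at 13.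
- Homogeneous hydrogenation with RhCl(PPh3)3 (H2 1 atm, benzene–EtOH, rt) saturates only the chain alkene and gives 12, which is now isolated.
- BCl3 with pentamethylbenzene as cation scavenger (CH2Cl2, −78 °C) then cleaves the four benzyl ethers by Lewis-acid dealkylation, with the benzyl groups ending up as 1-benzyl-2,3,4,5,6-pentamethylbenzene, and gives 13.

Further compounds
F1 | step 5 | (E)-1-[2,4-bis(benzyloxy)phenyl]-3-(4-hydroxy-3-iodophenyl)prop-2-en-1-one | O=C(/C=C/c1ccc(O)c(I)c1)c1ccc(OCc2ccccc2)cc1OCc1ccccc1
F2 | step 5 | 1-ethynyl-4-(methoxymethoxy)benzene | COCOc1ccc(C#C)cc1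
F3 | step 5 | (E)-1-[2,4-bis(benzyloxy)phenyl]-3-(4-hydroxy-3-{[4-(methoxymethoxy)phenyl]ethynyl}phenyl)prop-2-en-1-one | O=C(/C=C/c1ccc(O)c(C#Cc2ccc(OCOC)cc2)c1)c1ccc(OCc2ccccc2)cc1OCc1ccccc1
F4 | step 5 | 2,4-bis(benzyloxy)-1-iodobenzene | Ic1ccc(OCc2ccccc2)cc1OCc1ccccc1
F5 | step 5 | (E)-1-[2,4-bis(benzyloxy)phenyl]-3-{3-[2,4-bis(benzyloxy)benzoyl]-2-[4-(methoxymethoxy)phenyl]-1-benzofuran-5-yl}prop-2-en-1-one | O=C(/C=C/c1ccc2oc(-c3ccc(OCOC)cc3)c(C(=O)c3ccc(OCc4ccccc4)cc3OCc3ccccc3)c2c1)c1ccc(OCc2ccccc2)cc1OCc1ccccc1
F6 | step 6 | (2RS)-3-{[2,4-bis(benzyloxy)phenyl][(trimethylsilyl)oxy]methylidene}-5-{(E)-3-[2,4-bis(benzyloxy)phenyl]-3-oxoprop-1-en-1-yl}-2-{4-[(trimethylsilyl)oxy]phenyl}-2,3-dihydro-1-benzofuran (racemic, one enantiomer drawn) | O1[C@@H](c2ccc(O[Si](C)(C)C)cc2)C(=C(O[Si](C)(C)C)c2ccc(OCc3ccccc3)cc2OCc2ccccc2)c2cc(/C=C/C(=O)c3ccc(OCc4ccccc4)cc3OCc3ccccc3)ccc12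
F7 | step 6 | (E)-1-[2,4-bis(benzyloxy)phenyl]-3-(3-[2,4-bis(benzyloxy)benzoyl]-2-{4-[(trimethylsilyl)oxy]phenyl}-1-benzofuran-5-yl)prop-2-en-1-one | O=C(/C=C/c1ccc2oc(-c3ccc(O[Si](C)(C)C)cc3)c(C(=O)c3ccc(OCc4ccccc4)cc3OCc3ccccc3)c2c1)c1ccc(OCc2ccccc2)cc1OCc1ccccc1
F0 | step 7 | none | none
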